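**Retrosynthetic overview**
- Target ⇒ methyl 3-O-acetylshikimate + two (R)-2-methylbutanoic acids (double esterification last); the acid comes from an Evans methylation of an N-butanoyl (R)-4-benzyloxazolidinone.
- O-3 is told apart from O-4/O-5 on methyl shikimate by a butane-2,3-diacetal across the trans-4,5-diol, acetylation of O-3, then acetal removal.
- Methyl shikimate ⇐ ring-closing metathesis (C1=C2) of an acyclic diene-triol ester. This is the only carbocycle; it is closed after all three ring stereocentres exist. The dioxane of the diacetal is a temporary second ring, made afterwards and removed again.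
- Key C5–C6 bond: intermolecular indium-mediated carbonyl allylation of (2R,3R)-2,3-dihydroxypent-4-enal with methyl 2-(bromomethyl)acrylate; chelation control sets C-5.
- The aldehyde ⇐ D-ribose (methyl furanoside, 5-iodide, zinc fragmentation); ribose C-2 and C-3 become C-4 and C-3 of the target.

Assumption: the target is taken exactly as the SMILES reads, i.e. the (3R,4S,5R)-shikimate core with both 2-methylbutanoyl groups (R); glycosides 2 and 3 are drawn as the major β-anomers, the anomeric centre being destroyed in step 3.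

Ring positions are given in shikimate numbering (C-1 bears CO2Me, C-3 is the allylic oxygenated carbon).

**Step 1**
Reactants: 1 D-ribose
Product: 2 methyl β-D-ribofuranoside
Conditions: MeOH, H2SO4 (cat.), 0–5 °C, 16 h; then NaHCO3
Reagents that add atoms: methanol, CO
Why: Fischer glycosidation under kinetic control gives the furanoside (β major), locking C-1 as an acetal and leaving the primary 5-OH as the most reactive hydroxyl, with the ribose stereocentres untouched.

**Step 2**
Reactants: 2 methyl β-D-ribofuranoside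
Product: 3 methyl 5-deoxy-5-iodo-β-D-ribofuranoside
Conditions: PPh3, I2, imidazole, THF, reflux, 2 h
Reagents that add atoms: iodine, II
Why: Garegg–Samuelsson (Appel-type) iodination activates only the unhindered primary alcohol for SN2 displacement by iodide, and no stereocentre is involved.

**Step 3**
Reactants: 3 methyl 5-deoxy-5-iodo-β-D-ribofuranoside; 4 methyl 2-(bromomethyl)acrylate
Product: 7 methyl (4R,5S,6R)-4,5,6-trihydroxy-2-methylideneoct-7-enoate, via aldehyde (2R,3R)-2,3-dihydroxypent-4-enal 5 (not isolated), via allylindium reagent 6 (not isolated)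
Conditions: Zn dust, THF/H2O (4:1), ultrasound, 40 °C; then In powder, 4, rt
Reagents that add atoms: none
Why: Bernet–Vasella reductive fragmentation of the 5-iodofuranoside unmasks aldehyde 5, and the indium-mediated Barbier carbonyl allylation in water then goes through the α-hydroxy chelate (Cram-chelate model), so the allyl group adds to give the threo 4,5-diol, i.e. the new carbinol (C-5 of the ring) is R.

**Step 4**
Reactants: 7 methyl (4R,5S,6R)-4,5,6-trihydroxy-2-methylideneoct-7-enoate
Product: 8 methyl shikimate [methyl (3R,4S,5R)-3,4,5-trihydroxycyclohex-1-ene-1-carboxylate]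
Conditions: second-generation Grubbs catalyst (H2IMes)(PCy3)Cl2Ru=CHPh (5 mol %), CH2Cl2 (5 mM), 40 °C
Reagents that add atoms: none
Why: Ring-closing metathesis between the vinyl group and the 1,1-disubstituted acrylate alkene closes the six-membered ring with loss of ethene, tolerates the free hydroxyls and touches no stereocentre.

**Step 5**
Reactants: 8 methyl shikimate
Product: 9 methyl 4,5-O-[(2S,3S)-2,3-dimethoxybutane-2,3-diyl]shikimate
Conditions: butane-2,3-dione, HC(OMe)3, CSA (cat.), MeOH, reflux; then Et3N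
Reagents that add atoms: butane-2,3-dione, CC(=O)C(C)=O; trimethyl orthoformate, COC(OC)OC (the two OMe groups, in exchange with the solvent methanol, CO)
Why: Ley butane-2,3-diacetal protection (the diketone is turned into its tetramethyl bis-acetal in the flask) is thermodynamically selective for the trans-diequatorial 4,5-diol, the two new acetal centres being set (2S,3S) by the double anomeric effect (both OMe axial) on the trans-fused dioxane, so only the allylic 3-OH stays free.

**Step 6**
Reactants: 9 methyl 4,5-O-[(2S,3S)-2,3-dimethoxybutane-2,3-diyl]shikimate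
Product: 10 methyl 3-O-acetyl-4,5-O-[(2S,3S)-2,3-dimethoxybutane-2,3-diyl]shikimate
Conditions: Ac2O, pyridine, DMAP (cat.), CH2Cl2, 0 °C → rt
Reagents that add atoms: acetic anhydride, CC(=O)OC(C)=O
Why: DMAP-catalysed acetylation of the only free hydroxyl proceeds with retention at C-3 because the C–O bond is not broken.

**Step 7**
Reactants: 10 methyl 3-O-acetyl-4,5-O-[(2S,3S)-2,3-dimethoxybutane-2,3-diyl]shikimate
Product: 11 methyl 3-O-acetylshikimate [methyl (3R,4S,5R)-3-acetoxy-4,5-dihydroxycyclohex-1-ene-1-carboxylate]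
Conditions: TFA/H2O (9:1), CH2Cl2, 0 °C → rt, 15 min; toluene co-evaporation
Reagents that add atoms: none
Why: Acid-catalysed acetal hydrolysis removes the diacetal within minutes while the esters survive, and the short cold acidic exposure keeps acetyl migration from O-3 to O-4 negligible.

**Step 8**
Reactants: 12 (R)-4-benzyl-1,3-oxazolidin-2-one; 13 butanoyl chloride
Product: 14 (R)-4-benzyl-3-butanoyl-1,3-oxazolidin-2-one
Conditions: Et3N, DMAP (cat.), CH2Cl2, 0 °C → rt
Reagents that add atoms: none
Why: DMAP-catalysed N-acylation of the oxazolidinone gives the Evans imide without touching the auxiliary stereocentre.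

**Step 9**
Reactants: 14 (R)-4-benzyl-3-butanoyl-1,3-oxazolidin-2-one
Product: 16 (R)-4-benzyl-3-[(2R)-2-methylbutanoyl]-1,3-oxazolidin-2-one, via sodium Z-enolate 15 (not isolated)
Conditions: NaN(SiMe3)2, THF, −78 °C; then MeI, −78 °C; chromatography to a single diastereomer
Reagents that add atoms: iodomethane, CI
Why: Evans asymmetric alkylation: the chelated Z-enolate is methylated on the face opposite the benzyl group, which with the (R)-auxiliary and an ethyl-bearing enolate carbon gives the (2R) centre (about 10:1 before purification).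

**Step 10**
Reactants: 16 (R)-4-benzyl-3-[(2R)-2-methylbutanoyl]-1,3-oxazolidin-2-one
Product: 18 (R)-2-methylbutanoic acid, via lithium peroxycarboxylate 17 (not isolated)
Conditions: LiOH, H2O2 (30 % aq.), THF/H2O (3:1), 0 °C; then Na2SO3 (aq.); then HCl to pH 2, extraction, distillation
Reagents that add atoms: hydrogen peroxide, OO (as LiOOH; one O ends in the carboxyl OH)
Why: LiOOH attacks the exocyclic imide carbonyl selectively (Evans auxiliary cleavage) under conditions too mild to enolise the α-centre, and sulfite reduces the peracid salt to the acid while the auxiliary is recovered.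

**Step 11**
Reactants: 11 methyl 3-O-acetylshikimate; 18 (R)-2-methylbutanoic acid (2.5–3 equiv)
Product: 20 methyl (3R,4S,5R)-3-acetoxy-4,5-bis{[(2R)-2-methylbutanoyl]oxy}cyclohex-1-ene-1-carboxylate (CNP0132712.1), via 5-O-monoester 19 (not isolated)
Conditions: DCC, DMAP (cat.), CH2Cl2, 0 °C → rt
Reagents that add atoms: none
Why: Steglich esterification acylates the less hindered 5-OH first and then the 4-OH with retention at both carbinols, and a simple α-alkyl acid does not epimerise under carbodiimide/DMAP activation.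

**Compound list**
1 | D-ribose (drawn in the open-chain aldehydo form) | O=C[C@H](O)[C@H](O)[C@H](O)CO | starting material
2 | methyl β-D-ribofuranoside | CO[C@@H]1O[C@H](CO)[C@@H](O)[C@H]1O | intermediate
3 | methyl 5-deoxy-5-iodo-β-D-ribofuranoside | CO[C@@H]1O[C@H](CI)[C@@H](O)[C@H]1O | intermediate
4 | methyl 2-(bromomethyl)acrylate | C=C(CBr)C(=O)OC | starting material
5 | (2R,3R)-2,3-dihydroxypent-4-enal | O=C[C@H](O)[C@H](O)C=C | intermediate (not isolated)
6 | [2-(methoxycarbonyl)prop-2-en-1-yl]indium (allylindium reagent, written in its monovalent indium form) | C=C(C[In])C(=O)OC | intermediate (not isolated)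
7 | methyl (4R,5S,6R)-4,5,6-trihydroxy-2-methylideneoct-7-enoate | C=C[C@@H](O)[C@@H](O)[C@H](O)CC(=C)C(=O)OC | intermediate
8 | methyl shikimate, methyl (3R,4S,5R)-3,4,5-trihydroxycyclohex-1-ene-1-carboxylate | COC(=O)C1=C[C@@H](O)[C@@H](O)[C@H](O)C1 | intermediate
9 | methyl 4,5-O-[(2S,3S)-2,3-dimethoxybutane-2,3-diyl]shikimate (trans-fused dioxane, both OMe axial, 3-OH free) | COC(=O)C1=C[C@@H](O)[C@H]2O[C@](C)(OC)[C@@](C)(OC)O[C@@H]2C1 | intermediate
10 | methyl 3-O-acetyl-4,5-O-[(2S,3S)-2,3-dimethoxybutane-2,3-diyl]shikimate | COC(=O)C1=C[C@@H](OC(C)=O)[C@H]2O[C@](C)(OC)[C@@](C)(OC)O[C@@H]2C1 | intermediate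
11 | methyl 3-O-acetylshikimate | COC(=O)C1=C[C@@H](OC(C)=O)[C@@H](O)[C@H](O)C1 | intermediate
12 | (R)-4-benzyl-1,3-oxazolidin-2-one | O=C1N[C@H](Cc2ccccc2)CO1 | starting material
13 | butanoyl chloride | CCCC(=O)Cl | starting material
14 | (R)-4-benzyl-3-butanoyl-1,3-oxazolidin-2-one | CCCC(=O)N1[C@H](Cc2ccccc2)COC1=O | intermediate
15 | sodium (1Z)-1-[(4R)-4-benzyl-2-oxo-1,3-oxazolidin-3-yl]but-1-en-1-olate | CC/C=C(\[O-])N1[C@H](Cc2ccccc2)COC1=O.[Na+] | intermediate (not isolated)
16 | (R)-4-benzyl-3-[(2R)-2-methylbutanoyl]-1,3-oxazolidin-2-one | CC[C@@H](C)C(=O)N1[C@H](Cc2ccccc2)COC1=O | intermediate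
17 | lithium (2R)-2-methylbutaneperoxoate | CC[C@@H](C)C(=O)O[O-].[Li+] | intermediate (not isolated)
18 | (R)-2-methylbutanoic acid | CC[C@@H](C)C(=O)O | intermediate
19 | methyl 3-O-acetyl-5-O-[(2R)-2-methylbutanoyl]shikimate (4-OH free) | COC(=O)C1=C[C@@H](OC(C)=O)[C@@H](O)[C@H](OC(=O)[C@H](C)CC)C1 | intermediate (not isolated)
20 | methyl (3R,4S,5R)-3-acetoxy-4,5-bis{[(2R)-2-methylbutanoyl]oxy}cyclohex-1-ene-1-carboxylate | CC[C@@H](C)C(=O)O[C@@H]1[C@H](OC(C)=O)C=C(C(=O)OC)C[C@H]1OC(=O)[C@H](C)CC | target

**Totals**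
Total step count: 11. Longest linear sequence: 8 steps (steps 1–7, then step 11); steps 8–10 are a three-step side branch.

**Three steps most likely to fail**

Step 3. The free dihydroxy-aldehyde 5 cannot be purified. The chelation-controlled diastereoselectivity at C-5 may be only moderate. The γ-hydroxy-α-methylene ester 7 can lactonise if the work-up turns acidic.
Fallback (sets out from 3, comes back at 8): replace chelation control by Felkin–Anh control followed by inversion.
- Iodide 3 with 2,2-dimethoxypropane and TsOH (cat.) in acetone gives methyl 5-deoxy-5-iodo-2,3-O-isopropylidene-β-D-ribofuranoside F1.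
- Zn dust in THF/H2O under ultrasound gives the isolable aldehyde (4R,5R)-2,2-dimethyl-5-vinyl-1,3-dioxolane-4-carbaldehyde F2.
- In powder and 4 in THF/H2O, now with no chelating hydroxyl, give mainly the erythro alcohol methyl (4S)-4-[(4S,5R)-2,2-dimethyl-5-vinyl-1,3-dioxolan-4-yl]-4-hydroxy-2-methylidenebutanoate F3.
- Mitsunobu inversion (4-nitrobenzoic acid, PPh3, DIAD, THF) gives methyl (4R)-4-[(4S,5R)-2,2-dimethyl-5-vinyl-1,3-dioxolan-4-yl]-2-methylidene-4-[(4-nitrobenzoyl)oxy]butanoate F4.
- Ring-closing metathesis as in step 4 gives methyl 3,4-O-isopropylidene-5-O-(4-nitrobenzoyl)shikimate F5.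
- K2CO3 in MeOH at 0 °C gives methyl 3,4-O-isopropylideneshikimate F6, and 80 % aqueous AcOH at 40 °C then gives 8.

Step 4. The unprotected triol is poorly soluble in CH2Cl2. The free allylic alcohol can be isomerised by ruthenium hydrides. The acrylate alkene is a sluggish metathesis partner.
Fallback (sets out from 7, comes back at 8): mask the hydroxyls before ring closure.
- Triol 7 with Ac2O, pyridine and DMAP (cat.) gives methyl (4R,5S,6R)-4,5,6-triacetoxy-2-methylideneoct-7-enoate F7.
- Ring-closing metathesis (same catalyst, toluene, 80 °C) gives methyl 3,4,5-tri-O-acetylshikimate F8.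
- K2CO3 (cat.) in MeOH at 0 °C returns 8.

Step 11. In the diol 11 the 3-acetyl group can migrate to the cis 4-OH under the basic acylation conditions (or already in step 7), which would scramble the ester pattern. The flanked 4-OH is also slow to acylate.
Fallback (sets out from 9, comes back at 20): put the acetate on last.
- Alcohol 9 with TBDPSCl and imidazole in DMF gives methyl 3-O-(tert-butyldiphenylsilyl)-4,5-O-[(2S,3S)-2,3-dimethoxybutane-2,3-diyl]shikimate F9.
- TFA/H2O (9:1) gives methyl 3-O-(tert-butyldiphenylsilyl)shikimate F10.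
- Acid 18 with DCC and DMAP gives methyl 3-O-(tert-butyldiphenylsilyl)-4,5-bis-O-[(2R)-2-methylbutanoyl]shikimate F11.
- HF·pyridine in THF gives methyl 4,5-bis-O-[(2R)-2-methylbutanoyl]shikimate F12, which is acetylated at once (Ac2O, pyridine, DMAP) to 20.

**Further compounds**
F1 | step 3 | methyl 5-deoxy-5-iodo-2,3-O-isopropylidene-β-D-ribofuranoside | CO[C@@H]1O[C@H](CI)[C@H]2OC(C)(C)O[C@@H]12
F2 | step 3 | (4R,5R)-2,2-dimethyl-5-vinyl-1,3-dioxolane-4-carbaldehyde | O=C[C@@H]1OC(C)(C)O[C@@H]1C=C
F3 | step 3 | methyl (4S)-4-[(4S,5R)-2,2-dimethyl-5-vinyl-1,3-dioxolan-4-yl]-4-hydroxy-2-methylidenebutanoate | C=C[C@H]1OC(C)(C)O[C@H]1[C@@H](O)CC(=C)C(=O)OC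
F4 | step 3 | methyl (4R)-4-[(4S,5R)-2,2-dimethyl-5-vinyl-1,3-dioxolan-4-yl]-2-methylidene-4-[(4-nitrobenzoyl)oxy]butanoate | C=C[C@H]1OC(C)(C)O[C@H]1[C@H](OC(=O)c2ccc(cc2)[N+](=O)[O-])CC(=C)C(=O)OC
F5 | step 3 | methyl 3,4-O-isopropylidene-5-O-(4-nitrobenzoyl)shikimate | COC(=O)C1=C[C@H]2OC(C)(C)O[C@H]2[C@H](OC(=O)c3ccc(cc3)[N+](=O)[O-])C1
F6 | step 3 | methyl 3,4-O-isopropylideneshikimate | COC(=O)C1=C[C@H]2OC(C)(C)O[C@H]2[C@H](O)C1
F7 | step 4 | methyl (4R,5S,6R)-4,5,6-triacetoxy-2-methylideneoct-7-enoate | C=C[C@@H](OC(C)=O)[C@@H](OC(C)=O)[C@H](OC(C)=O)CC(=C)C(=O)OC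
F8 | step 4 | methyl 3,4,5-tri-O-acetylshikimate | COC(=O)C1=C[C@@H](OC(C)=O)[C@@H](OC(C)=O)[C@H](OC(C)=O)C1
F9 | step 11 | methyl 3-O-(tert-butyldiphenylsilyl)-4,5-O-[(2S,3S)-2,3-dimethoxybutane-2,3-diyl]shikimate | COC(=O)C1=C[C@@H](O[Si](c3ccccc3)(c3ccccc3)C(C)(C)C)[C@H]2O[C@](C)(OC)[C@@](C)(OC)O[C@@H]2C1
F10 | step 11 | methyl 3-O-(tert-butyldiphenylsilyl)shikimate | COC(=O)C1=C[C@@H](O[Si](c2ccccc2)(c2ccccc2)C(C)(C)C)[C@@H](O)[C@H](O)C1
F11 | step 11 | methyl 3-O-(tert-butyldiphenylsilyl)-4,5-bis-O-[(2R)-2-methylbutanoyl]shikimate | COC(=O)C1=C[C@@H](O[Si](c2ccccc2)(c2ccccc2)C(C)(C)C)[C@@H](OC(=O)[C@H](C)CC)[C@H](OC(=O)[C@H](C)CC)C1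
F12 | step 11 | methyl 4,5-bis-O-[(2R)-2-methylbutanoyl]shikimate | COC(=O)C1=C[C@@H](O)[C@@H](OC(=O)[C@H](C)CC)[C@H](OC(=O)[C@H](C)CC)C1
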